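The ring is numbered C1 (free acid), C2 (4-hydroxyphenyl), C3 (ester), C4 (catechol). The cyclobutane alternates carboxyl-bearing carbons (C1, C3) and aryl-bearing carbons (C2, C4). With a nitrogen atom temporarily bridging C1 and C4, C1–C2 becomes a Michael bond and C3–C4 a Mannich bond. The key step exploits this polarity. An exo-selective, silver-catalysed asymmetric [3+2] cycloaddition of a glycine aldimine (C1–N–C4) with a 4-benzyloxycinnamate (C2=C3) forms both bonds and four stereocentres at once. Its product is a pyrrolidine, and stereoretentive extrusion of the nitrogen as N2 then closes C1–C4. Base inverts C1 to the all-trans ring, orthogonal esters let bought (R)-danshensu be attached at C3, and one hydrogenolysis removes seven benzyl groups.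

Key step: step 3

Assumption: (R)-DTBM-SEGPHOS is written for the (2R,3R,4S,5S) series of 7 by analogy only. The sense of induction has to be checked on 7, and the equally available (S)-ligand is used if it is opposite.

Step 1
Reactants: 1 4-(benzyloxy)benzaldehyde; 2 tert-butyl 2-(diethoxyphosphoryl)acetate
Product: 3 tert-butyl (E)-3-[4-(benzyloxy)phenyl]prop-2-enoate
Conditions: NaH, THF, 0 °C to rt
Reagents that add atoms: none
Why: Horner-Wadsworth-Emmons olefination of an aromatic aldehyde with a stabilised phosphonate should give the E-enoate under the usual thermodynamic control of the addition-elimination sequence; no stereocentre is formed.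

Step 2
Reactants: 4 3,4-bis(benzyloxy)benzaldehyde; 5 glycine benzyl ester hydrochloride
Product: 6 benzyl N-[(E)-3,4-bis(benzyloxy)benzylidene]glycinate
Conditions: Et3N, MgSO4, CH2Cl2, rt
Reagents that add atoms: none
Why: Imine condensation of the liberated primary amine with the aromatic aldehyde, driven by the drying agent, should give the E-aldimine; no stereocentre is formed.

Step 3
Reactants: 3 tert-butyl (E)-3-[4-(benzyloxy)phenyl]prop-2-enoate; 6 benzyl N-[(E)-3,4-bis(benzyloxy)benzylidene]glycinate
Product: 7 2-benzyl 4-tert-butyl (2R,3R,4S,5S)-3-[4-(benzyloxy)phenyl]-5-[3,4-bis(benzyloxy)phenyl]pyrrolidine-2,4-dicarboxylate (exo adduct: 2,5-cis, 2,3-cis, 3,4-trans, 4,5-trans)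
Conditions: AgOTf (5 mol %), KN(SiMe3)2 (5 mol %), (R)-DTBM-SEGPHOS (6 mol %), 4 Å MS, toluene, 0 °C to rt
Reagents that add atoms: none
Why: AgN(SiMe3)2 on the chiral bisphosphine deprotonates 6 to an N,O-chelated W-shaped azomethine ylide of monovalent silver, whose glycinate carbon (future C1) adds to the beta-carbon of 3 (future C2), after which the ester enolate carbon (future C3) attacks the imine carbon (future C4); this is a catalytic asymmetric 1,3-dipolar cycloaddition of the exo-selective type known for acrylates and beta-nitrostyrenes. The pyrrolidine ring closes in a concerted [3+2] sense or, in the stepwise limit, by a 5-endo-trig Mannich closure that follows the intermolecular Michael addition. C1 and C4 should come out cis because the chelate fixes the W geometry of the ylide, C2 and C3 trans because the E geometry of 3 is transferred suprafacially, and C3 and C4 trans (exo) because one alkene substituent must lie under the ligand and the flat aryl group fits there better than CO2tBu. The absolute sense is set by the ligand, whose 3,5-di-tert-butyl-4-methoxyphenyl groups leave one face of the ylide open. The step needs regio-, exo- and facial selectivity: regioselectivity is secured by the matched polarity of the nucleophilic glycinate terminus and the electrophilic beta-carbon, and exo selectivity by the bulky tert-butyl ester. The exo adduct places both aryl groups on one ring face, the only relationship that no later step could correct.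

Step 4
Reactants: 7 2-benzyl 4-tert-butyl (2R,3R,4S,5S)-3-[4-(benzyloxy)phenyl]-5-[3,4-bis(benzyloxy)phenyl]pyrrolidine-2,4-dicarboxylate
Product: 9 1-benzyl 3-tert-butyl (1S,2R,3S,4S)-2-[4-(benzyloxy)phenyl]-4-[3,4-bis(benzyloxy)phenyl]cyclobutane-1,3-dicarboxylate (C1 ester cis to both aryl groups), via 1,1-diazene 8 (not isolated)
Conditions: PhI(OH)OTs (2.5 equiv), NH4O2CNH2 (8 equiv), CF3CH2OH, 80 °C
Reagents that add atoms: none
Why: Contractive nitrogen extrusion from a pyrrolidine, in which the iodonitrene made from PhI(OH)OTs and ammonia aminates the ring nitrogen, further oxidation gives 1,1-diazene 8, loss of N2 leaves a singlet 1,4-biradical stabilised by the ester at C1 and the aryl group at C4, and its fast collapse should form C1–C4 with retention at both carbons.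

Step 5
Reactants: 9 1-benzyl 3-tert-butyl (1S,2R,3S,4S)-2-[4-(benzyloxy)phenyl]-4-[3,4-bis(benzyloxy)phenyl]cyclobutane-1,3-dicarboxylate
Product: 10 1-benzyl 3-tert-butyl (1R,2R,3S,4S)-2-[4-(benzyloxy)phenyl]-4-[3,4-bis(benzyloxy)phenyl]cyclobutane-1,3-dicarboxylate (all-trans)
Conditions: NaOCH2Ph (0.3 equiv), PhCH2OH/THF, 50 °C
Reagents that add atoms: none
Why: Thermodynamic epimerisation through the ester enolate should invert only C1, whose ester alone stands cis to both neighbouring aryl groups, because the matched alkoxide is degenerate towards the benzyl ester and too hindered to attack the tert-butyl ester, C3 already has its preferred orientation, and C2 and C4 are not acidic.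

Step 6
Reactants: 10 1-benzyl 3-tert-butyl (1R,2R,3S,4S)-2-[4-(benzyloxy)phenyl]-4-[3,4-bis(benzyloxy)phenyl]cyclobutane-1,3-dicarboxylate
Product: 11 all-trans monoacid with free CO2H at C3 and benzyl ester at C1, (1R,2S,3S,4R) in the ring numbering of the target
Conditions: CF3CO2H/CH2Cl2 (1:4), 0 °C to rt
Reagents that add atoms: none
Why: Acidolysis of the tert-butyl ester by E1-type loss of the tert-butyl cation should leave the benzyl ester, the benzyl ethers and all four ring stereocentres untouched.

Step 7
Reactants: 12 sodium (R)-3-(3,4-dihydroxyphenyl)lactate (sodium danshensu)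
Product: 13 benzyl (R)-3-[3,4-bis(benzyloxy)phenyl]-2-hydroxypropanoate
Conditions: BnBr (3.3 equiv), K2CO3, DMF, argon, rt
Reagents that add atoms: benzyl bromide BrCc1ccccc1
Why: Williamson-type SN2 O-alkylation of the carboxylate and the two phenolates; K2CO3 neither deprotonates the secondary alcohol nor enolises the alpha-hydroxy ester, so the bought R stereocentre is kept.

Step 8
Reactants: 11 all-trans monoacid; 13 benzyl (R)-3-[3,4-bis(benzyloxy)phenyl]-2-hydroxypropanoate
Product: 14 heptabenzyl-protected target, ring (1R,2R,3S,4S), side chain R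
Conditions: DIC, DMAP (0.3 equiv), CH2Cl2, 0 °C to rt
Reagents that add atoms: none
Why: Steglich esterification (carbodiimide activation with DMAP acyl transfer) does not break the C–O bond at the carbinol centre of 13, so R is retained, and any enolisation of the activated acid at C3 would return to the favoured trans orientation.

Step 9
Reactants: 14 heptabenzyl-protected target
Product: 15 (1R,2R,3S,4S)-3-{[(1R)-1-carboxy-2-(3,4-dihydroxyphenyl)ethoxy]carbonyl}-4-(3,4-dihydroxyphenyl)-2-(4-hydroxyphenyl)cyclobutane-1-carboxylic acid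
Conditions: H2 (1 atm), Pd/C, THF/MeOH, rt, work-up under argon
Reagents that add atoms: none
Why: Catalytic hydrogenolysis should cleave five aryl benzyl ethers and two benzyl esters, while the acyloxy-bearing carbon is only homobenzylic and the cyclobutane C–C bonds resist one atmosphere of hydrogen, so all five stereocentres persist.

Compound list
1 | 4-(benzyloxy)benzaldehyde | O=Cc1ccc(OCc2ccccc2)cc1 | starting material
2 | tert-butyl 2-(diethoxyphosphoryl)acetate | CCOP(=O)(CC(=O)OC(C)(C)C)OCC | starting material
3 | tert-butyl (E)-3-[4-(benzyloxy)phenyl]prop-2-enoate | CC(C)(C)OC(=O)/C=C/c1ccc(OCc2ccccc2)cc1 | intermediate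
4 | 3,4-bis(benzyloxy)benzaldehyde | O=Cc1ccc(OCc2ccccc2)c(OCc2ccccc2)c1 | starting material
5 | glycine benzyl ester hydrochloride | [Cl-].[NH3+]CC(=O)OCc1ccccc1 | starting material
6 | benzyl N-[(E)-3,4-bis(benzyloxy)benzylidene]glycinate | O=C(OCc1ccccc1)C/N=C/c1ccc(OCc2ccccc2)c(OCc2ccccc2)c1 | intermediate
7 | 2-benzyl 4-tert-butyl (2R,3R,4S,5S)-3-[4-(benzyloxy)phenyl]-5-[3,4-bis(benzyloxy)phenyl]pyrrolidine-2,4-dicarboxylate | O=C(OCc1ccccc1)[C@H]1[C@@H](c2ccc(OCc3ccccc3)cc2)[C@H](C(=O)OC(C)(C)C)[C@@H](c2ccc(OCc3ccccc3)c(OCc3ccccc3)c2)N1 | intermediate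
8 | 1,1-diazene (N-nitrene) of pyrrolidine 7, same four configurations, not isolated | O=C(OCc1ccccc1)[C@H]1[C@@H](c2ccc(OCc3ccccc3)cc2)[C@H](C(=O)OC(C)(C)C)[C@@H](c2ccc(OCc3ccccc3)c(OCc3ccccc3)c2)[N+]1=[N-] | intermediate
9 | 1-benzyl 3-tert-butyl (1S,2R,3S,4S)-2-[4-(benzyloxy)phenyl]-4-[3,4-bis(benzyloxy)phenyl]cyclobutane-1,3-dicarboxylate | O=C(OCc1ccccc1)[C@H]1[C@@H](c2ccc(OCc3ccccc3)cc2)[C@H](C(=O)OC(C)(C)C)[C@H]1c1ccc(OCc2ccccc2)c(OCc2ccccc2)c1 | intermediate
10 | 1-benzyl 3-tert-butyl (1R,2R,3S,4S)-2-[4-(benzyloxy)phenyl]-4-[3,4-bis(benzyloxy)phenyl]cyclobutane-1,3-dicarboxylate | O=C(OCc1ccccc1)[C@@H]1[C@@H](c2ccc(OCc3ccccc3)cc2)[C@H](C(=O)OC(C)(C)C)[C@H]1c1ccc(OCc2ccccc2)c(OCc2ccccc2)c1 | intermediate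
11 | all-trans monoacid, CO2H at C3 and CO2Bn at C1, (1R,2S,3S,4R) in target numbering | O=C(OCc1ccccc1)[C@@H]1[C@@H](c2ccc(OCc3ccccc3)cc2)[C@H](C(=O)O)[C@H]1c1ccc(OCc2ccccc2)c(OCc2ccccc2)c1 | intermediate
12 | sodium (R)-3-(3,4-dihydroxyphenyl)lactate | O[C@H](Cc1ccc(O)c(O)c1)C(=O)[O-].[Na+] | starting material
13 | benzyl (R)-3-[3,4-bis(benzyloxy)phenyl]-2-hydroxypropanoate | O[C@H](Cc1ccc(OCc2ccccc2)c(OCc2ccccc2)c1)C(=O)OCc1ccccc1 | intermediate
14 | heptabenzyl-protected target, ring (1R,2R,3S,4S), side chain R | O=C(OCc1ccccc1)[C@@H]1[C@@H](c2ccc(OCc3ccccc3)cc2)[C@H](C(=O)O[C@H](Cc2ccc(OCc3ccccc3)c(OCc3ccccc3)c2)C(=O)OCc2ccccc2)[C@H]1c1ccc(OCc2ccccc2)c(OCc2ccccc2)c1 | intermediate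
15 | CNP0270917.1 | O=C(O)[C@@H]1[C@@H](c2ccc(O)cc2)[C@H](C(=O)O[C@H](Cc2ccc(O)c(O)c2)C(=O)O)[C@H]1c1ccc(O)c(O)c1 | target

Total step count: 9. Longest linear sequence: 7 steps (1, 3, 4, 5, 6, 8, 9).

Steps most likely to fail

Step 3. The conjugate addition to the beta-aryl enoate may be sluggish. The ylide could then be consumed by self-condensation, and the slow reaction could leak into the endo mode or lose facial selectivity. The fallback sets out from 6 and comes back at 7, and it replaces the ester dipolarophile by a much more electrophilic acyl surrogate. Commercial (E)-4-benzyloxycinnamic acid is condensed with 3,5-dimethylpyrazole (DIC, DMAP, CH2Cl2) to (E)-3-[4-(benzyloxy)phenyl]-1-(3,5-dimethylpyrazol-1-yl)prop-2-en-1-one F1. Cycloaddition of F1 with 6 under Cu(CH3CN)4BF4, a chiral ferrocenyl P,N ligand and Et3N (an exo-selective system of monovalent copper) should give the 4-acylpyrazole pyrrolidine F2 with the configuration of 7. LiOC(CH3)3 in THF at −20 °C then exchanges the pyrazole for tert-butoxide, faster than it touches the benzyl ester, and gives 7.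

Step 4. The 1,4-biradical may fragment across C2–C3 into two cinnamates instead of closing to the crowded ring. The trivalent iodine reagent may also oxidise the electron-rich benzyloxyarenes in the fluorinated alcohol. The fallback sets out from 7 and comes back at 9, and it reaches the same diazene 8 without any oxidant. Sulfonyl azide transfer to the ring nitrogen with 1-(azidosulfonyl)-2,3-dimethylimidazolium triflate (MeCN, 0 °C to rt) gives the isolable pyrrolidine-1-sulfonyl azide F3. Heating F3 in toluene at 110 °C triggers a Curtius-type shift of the amine nitrogen and loss of the sulfur unit, followed by extrusion of nitrogen in a non-polar medium, to give 9.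

Step 5. The proton may return only slowly to the ring face that carries both aryl groups. Long heating would then be needed, and alkoxide exchange at the tert-butyl ester would begin to erase the difference between the two esters. The fallback sets out from 9 and comes back at 11 by reversing the order of events. CF3CO2H/CH2Cl2 first gives the C1-epimeric monoacid F4. NaOCH2Ph (2.5 equiv) in PhCH2OH at 80 °C then epimerises C1, while C3 is shielded as its carboxylate against both enolisation and exchange. Acidification gives 11.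

Further compounds
F1 | step 3 | (E)-3-[4-(benzyloxy)phenyl]-1-(3,5-dimethylpyrazol-1-yl)prop-2-en-1-one | Cc1cc(C)n(C(=O)/C=C/c2ccc(OCc3ccccc3)cc2)n1
F2 | step 3 | benzyl (2R,3R,4S,5S)-3-[4-(benzyloxy)phenyl]-5-[3,4-bis(benzyloxy)phenyl]-4-(3,5-dimethylpyrazole-1-carbonyl)pyrrolidine-2-carboxylate | O=C(OCc1ccccc1)[C@H]1[C@@H](c2ccc(OCc3ccccc3)cc2)[C@H](C(=O)n2nc(C)cc2C)[C@@H](c2ccc(OCc3ccccc3)c(OCc3ccccc3)c2)N1
F3 | step 4 | 2-benzyl 4-tert-butyl (2R,3R,4S,5S)-1-(azidosulfonyl)-3-[4-(benzyloxy)phenyl]-5-[3,4-bis(benzyloxy)phenyl]pyrrolidine-2,4-dicarboxylate | O=C(OCc1ccccc1)[C@H]1[C@@H](c2ccc(OCc3ccccc3)cc2)[C@H](C(=O)OC(C)(C)C)[C@@H](c2ccc(OCc3ccccc3)c(OCc3ccccc3)c2)N1S(=O)(=O)N=[N+]=[N-]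
F4 | step 5 | C1-epimeric monoacid, CO2H at C3 and CO2Bn at C1 cis to both aryl groups, (1S,2S,3S,4R) in target numbering | O=C(OCc1ccccc1)[C@H]1[C@@H](c2ccc(OCc3ccccc3)cc2)[C@H](C(=O)O)[C@H]1c1ccc(OCc2ccccc2)c(OCc2ccccc2)c1
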